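**Retrosynthetic overview**
1. Target 8 ⇐ racemic α-aryl ketone 5 (C=O → CHOH): both stereocentres are set together in the last step by asymmetric hydrogenation with dynamic kinetic resolution.
2. Ketone 5 ⇐ aryl–Cα disconnection between the free ortho carbon of eugenol (3) and the α-carbon of 3′,4′-dimethoxypropiophenone (1). Both carbons are natural nucleophiles, so the ketone enters as its umpoled enolate, the enolonium 4 (an O–iodine(III) enol ether).
3. Enolonium 4 ⇐ TMS enol ether 2 ⇐ ketone 1.
4. No ring is formed: both benzene rings, the allyl group and all three methoxy groups are bought with 1 and 3.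

Assumption: PhI(OAc)2 and trans-RuCl2[(R)-xylbinap][(R)-daipen] count as commercial reagents; ketone 5 is made racemic on purpose because its stereocentre is equilibrated in step 3.

**Route**

Step 1
Reactants: 1 1-(3,4-dimethoxyphenyl)propan-1-one
Product: 2 (Z)-[1-(3,4-dimethoxyphenyl)prop-1-en-1-yl]oxy(trimethyl)silane
Conditions: TMSOTf (1.2 equiv), Et3N (1.5 equiv), CH2Cl2, 0 °C → rt; pentane extraction, Kugelrohr distillation
Reagents that add atoms: trimethylsilyl trifluoromethanesulfonate, C[Si](C)(C)OS(=O)(=O)C(F)(F)F
Why: Soft enolisation and O-silylation of an aryl ethyl ketone gives the thermodynamic (Z)-silyl enol ether, with only one enolisable side so no regiochemical issue (silyl enol ether formation).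

Step 2
Reactants: 2 (Z)-[1-(3,4-dimethoxyphenyl)prop-1-en-1-yl]oxy(trimethyl)silane; 3 eugenol (4-allyl-2-methoxyphenol)
Product: 5 rac-2-(5-allyl-2-hydroxy-3-methoxyphenyl)-1-(3,4-dimethoxyphenyl)propan-1-one, via enolonium O-iodanyl enol ether 4 (not isolated)
Conditions: PhI(OAc)2 (1.05 equiv), BF3·OEt2 (1.5 equiv), CH2Cl2, −78 °C, slow addition of 2; then 3 (2.5 equiv), −78 → −40 °C; cold aq NaHCO3 quench
Reagents that add atoms: (diacetoxyiodo)benzene, CC(=O)OI(OC(C)=O)c1ccccc1 (supplies the PhI(OAc) unit of intermediate 4 only; no atom of it remains in 5)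
Why: Proposed new method: umpoled-enolate (enolonium) Friedel–Crafts-type α-arylation, in which silyl-to-iodine(III) exchange turns 2 into the O-iodanyl enol ether 4, an α-keto cation equivalent with PhI as hypernucleofuge; its α-carbon is attacked by the only free ortho carbon of unprotected eugenol (para position blocked by allyl, OH either hydrogen-bonding to the iodine-bound acetate or exchanging onto iodine and delivering the enol ligand by reductive ligand coupling), followed by rearomatising tautomerisation. The closest known reaction types are enolonium α-arylation of ketones with indoles and pyrroles and iodine(III)-mediated oxidative enol–arene coupling. The new stereocentre is formed racemic and is set in step 3.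

Step 3
Reactants: 5 rac-2-(5-allyl-2-hydroxy-3-methoxyphenyl)-1-(3,4-dimethoxyphenyl)propan-1-one
Product: 8 4-allyl-2-[(1S,2S)-1-(3,4-dimethoxyphenyl)-1-hydroxypropan-2-yl]-6-methoxyphenol (target), via potassium phenoxide of ketone 6 (not isolated), via potassium phenoxide of alcohol 7 (not isolated)
Conditions: trans-RuCl2[(R)-xylbinap][(R)-daipen] (1 mol %), KOtBu (1.3 equiv), H2 (10 atm), i-PrOH, 25 °C; aq NH4Cl work-up kept at pH ≥ 7, Et3N-deactivated silica
Reagents that add atoms: potassium tert-butoxide, CC(C)(C)[O-].[K+] (supplies only the K+ of intermediates 6 and 7; no atom of it remains in 8)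
Why: Noyori asymmetric hydrogenation with dynamic kinetic resolution: excess alkoxide racemises C-2 of 6 through its enolate faster than reduction, the (R)-xylbinap/(R)-daipen Ru hydride adds to the Re face of the aryl ketone (1S, the same sense as acetophenone → (S)-alcohol), and only the (2S)-ketone presents that face in the Felkin–Anh (Cram) arrangement with the α-aryl group anti to hydride, giving the erythro (1S,2S) alcohol. This outer-sphere, C=O-selective catalyst leaves the allyl C=C untouched.

**Compound list**
1 | 1-(3,4-dimethoxyphenyl)propan-1-one (3′,4′-dimethoxypropiophenone) | CCC(=O)c1ccc(OC)c(OC)c1 | starting material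
2 | (Z)-[1-(3,4-dimethoxyphenyl)prop-1-en-1-yl]oxy(trimethyl)silane | C/C=C(\O[Si](C)(C)C)c1ccc(OC)c(OC)c1 | intermediate
3 | eugenol (4-allyl-2-methoxyphenol) | C=CCc1ccc(O)c(OC)c1 | starting material
4 | acetoxy(phenyl)-λ3-iodanyl (Z)-enol ether of 1 (enolonium, BF3-activated, not isolated) | C/C=C(\OI(OC(C)=O)c1ccccc1)c1ccc(OC)c(OC)c1 | intermediate
5 | rac-2-(5-allyl-2-hydroxy-3-methoxyphenyl)-1-(3,4-dimethoxyphenyl)propan-1-one | C=CCc1cc(OC)c(O)c(C(C)C(=O)c2ccc(OC)c(OC)c2)c1 | intermediate
6 | potassium 4-allyl-2-[1-(3,4-dimethoxyphenyl)-1-oxopropan-2-yl]-6-methoxyphenolate (racemising, not isolated) | C=CCc1cc(OC)c([O-])c(C(C)C(=O)c2ccc(OC)c(OC)c2)c1.[K+] | intermediate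
7 | potassium 4-allyl-2-[(1S,2S)-1-(3,4-dimethoxyphenyl)-1-hydroxypropan-2-yl]-6-methoxyphenolate (not isolated) | C=CCc1cc(OC)c([O-])c([C@H](C)[C@H](O)c2ccc(OC)c(OC)c2)c1.[K+] | intermediate
8 | 4-allyl-2-[(1S,2S)-1-(3,4-dimethoxyphenyl)-1-hydroxypropan-2-yl]-6-methoxyphenol | C=CCc1cc(OC)c(O)c([C@H](C)[C@H](O)c2ccc(OC)c(OC)c2)c1 | target

**Totals**
Total step count: 3. Longest linear sequence: 3 (1 → 2 → 5 → 8); eugenol 3 enters at step 2.

**Steps most likely to fail and fallbacks**

Step 2 (highest risk). The phenol may attack through oxygen to give the α-aryloxy ketone, or through the carbon para to OMe. The enolonium may homocouple, and the BF3/AcOH medium may cyclodehydrate 5 to a benzofuran if warmed. The fallback keeps the same bond but forces ortho delivery through an O–S tether; it sets out from 1 and 3 and comes back at 5. Ketone 1 is sulfenylated (LiHMDS, MeSSMe, THF, −78 °C) to 1-(3,4-dimethoxyphenyl)-2-(methylsulfanyl)propan-1-one F1. F1 is activated with NCS (CH2Cl2, −78 °C) and treated with eugenol 3 to give (4-allyl-2-methoxyphenoxy)(methyl)[1-(3,4-dimethoxyphenyl)-1-oxopropan-2-yl]sulfonium chloride F2. Et3N then triggers the Gassman-type [2,3]-sigmatropic rearrangement of F2 onto the free ortho carbon, and rearomatisation gives rac-2-(5-allyl-2-hydroxy-3-methoxyphenyl)-1-(3,4-dimethoxyphenyl)-2-(methylsulfanyl)propan-1-one F3. F3 cannot dehydrate to a benzofuran because its α-carbon is quaternary. SmI2 (THF/MeOH, −78 °C) cleaves the C–S bond next to the carbonyl without touching the allyl group and returns ketone 5.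

Step 3. The ortho-phenoxide may slow enolisation so that resolution is only kinetic, may bind ruthenium, or may erode the Felkin preference. The product also cyclises to a dihydrobenzofuran under acid. The fallback replaces catalytic dynamic resolution with substrate control plus physical resolution; it sets out from 5 and comes back at 8. Ketone 5 is reduced with L-Selectride (2.5 equiv, THF, −78 °C, the first equivalent consumed by the phenol) under Felkin–Anh control to the racemic erythro alcohol (1:1 mixture of (1S,2S) and (1R,2R)) F4. The enantiomers of F4 are separated by preparative chiral SFC (amylose tris(3,5-dimethylphenylcarbamate), CO2/MeOH) to collect 8.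

Step 1 (lowest risk). The TMS enol ether may hydrolyse on isolation or carry amine or triflate salts that spoil the iodine(III) step. The fallback makes 2 reductively without base; it sets out from 1 and comes back at 2. Ketone 1 is brominated (CuBr2, EtOAc/CHCl3, reflux) to 2-bromo-1-(3,4-dimethoxyphenyl)propan-1-one F5. F5 is converted by Zn dust and TMSCl (Et2O/MeCN, cat. TMEDA, 0 °C → rt) through its zinc enolate into silyl enol ether 2.

**Further compounds**
F1 | step 2 | 1-(3,4-dimethoxyphenyl)-2-(methylsulfanyl)propan-1-one (racemic) | CSC(C)C(=O)c1ccc(OC)c(OC)c1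
F2 | step 2 | (4-allyl-2-methoxyphenoxy)(methyl)[1-(3,4-dimethoxyphenyl)-1-oxopropan-2-yl]sulfonium chloride | C[S+](Oc1ccc(CC=C)cc1OC)C(C)C(=O)c1ccc(OC)c(OC)c1.[Cl-]
F3 | step 2 | rac-2-(5-allyl-2-hydroxy-3-methoxyphenyl)-1-(3,4-dimethoxyphenyl)-2-(methylsulfanyl)propan-1-one | C=CCc1cc(OC)c(O)c(C(C)(SC)C(=O)c2ccc(OC)c(OC)c2)c1
F4 | step 3 | racemic erythro 4-allyl-2-[1-(3,4-dimethoxyphenyl)-1-hydroxypropan-2-yl]-6-methoxyphenol, 1:1 (1S,2S)/(1R,2R) | C=CCc1cc(OC)c(O)c([C@H](C)[C@H](O)c2ccc(OC)c(OC)c2)c1.C=CCc1cc(OC)c(O)c([C@@H](C)[C@@H](O)c2ccc(OC)c(OC)c2)c1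
F5 | step 1 | 2-bromo-1-(3,4-dimethoxyphenyl)propan-1-one (racemic) | CC(Br)C(=O)c1ccc(OC)c(OC)c1
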